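The oak run, with equal charges of starting material and coupling partner, reaches 35.8% side product at 6.00 d. The elm run, with 0.14 M of coupling partner against 0.092 M, reaches 57.8%, so side product seems to follow the partner charged.

| flask | starting material | coupling partner | remark | time |
|---|---|---|---|---|
| birch | 0.092 M | 0.184 M | run made earlier |  |
| oak | 0.092 M | 0.092 M | run made earlier |  |
| elm | 0.092 M | 0.14 M | run made earlier |  |
| alder | 0.18 M | 0.184 M | run made earlier |  |
| north-west | 0.092 M | 0.184 M | everything together at the start | 6.0 d |
| south | 0.092 M (fed, over 5.0 d) | 0.184 M | all else is in the flask from the start; the feed brings no volume worth counting | 6.0 d |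
| east | 0.092 M | 0.184 M (in portions, 4, over 5.0 d) | first portion at the start, last at 5.0 d | 6.0 d |
| west | 0.092 M | 0.184 M (fed, over 5.0 d) | all else is in the flask from the start; the feed brings no volume worth counting | 6.0 d |

- birch (time / d: side product / %, double product / %, starting material / %): 0.625: 16.0, 8.0, 49.2; 1.25: 31.1, 9.8, 30.3; 1.67: 37.5, 5.8, 23.7; 2.50: 47.7, 6.1, 18.0; 3.00: 51.6, 4.0, 14.8; 4.00: 56.4, 5.7, 10.1
- oak (time / d: side product / %, double product / %, starting material / %): 1.25: 16.4, 1.6, 58.4; 2.50: 22.8, 0, 51.1; 4.00: 30.8, 2.6, 43.9; 5.00: 32.6, 0.9, 39.9; 6.00: 35.8, 0, 38.7; 8.00: 40.1, 1.8, 34.1
- elm (time / d: side product / %, double product / %, starting material / %): 1.25: 26.4, 3.6, 42.1; 2.50: 39.8, 2.3, 30.4; 4.00: 49.7, 2.4, 22.2; 5.00: 52.5, 3.5, 19.8; 6.00: 57.8, 1.1, 17.9; 8.00: 63.7, 1.9, 11.5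
- alder (time / d: side product / %, double product / %, starting material / %): 1.25: 31.5, 4.6, 41.9; 3.00: 43.8, 0, 32.2; 4.00: 45.5, 0.5, 28.7; 6.00: 51.7, 0.2, 25.9; 8.00: 54.6, 1.5, 20.5

(scatter of a reading: 1 percentage point)

- a species is counted by the starting material in it: one side product counts as two
- the analysis behind the earlier runs scatters by 1 percentage point, standard deviation

1. which flask leads in amount of side product, in percent of the starting material charged ("all alike" within 1.5 percentage points) (north-west / south / east / west / all alike)
2. how much side product is there at the end, in percent of the starting material charged: north-west
3. how much side product is there at the end, in percent of the starting material charged: south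
4. how much side product is there at the end, in percent of the starting material charged: east
5. how much side product is there at the end, in percent of the starting material charged: west

So the quantity to carry is the partner share: starting material found in side product per coupling partner charged, in moles, at 6.00 d. Oak's reading gives 35.8%, and elm's reading gives 38.0%.

But birch, with twice as much partner as starting material, already runs lower at 4.00 d: its share is 28.2% against oak's 30.8%. Scaling oak's share by that ratio gives north-west a share of 32.8%, so this reckoning expects 65.6% side product. The share was read in flasks with everything together from the start, so the reckoning stops at north-west.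

The forecast gives 61% for north-west, 57% for south, 53% for east and 52% for west, with north-west leading. Of south it says “South keeps the partner high”, and its south value is what the last birch reading taken over gives.

The flasks give 64.7%, 33.8%, 54.1% and 55.9% in that order, with north-west leading.

    starting material + coupling partner → mono adduct (k = 0.363 /M/h)
    coupling partner + mono adduct → double product (k = 0.679 /M/h)
    coupling partner + double product → tris adduct (k = 0.500 /M/h)
    coupling partner ⇌ dormant form (K = 4.60, k = 0.0392 /h)
    starting material + double product → side product (k = 1.85 /M/h)

North-west's share comes to 32.4%, beside the reckoned 32.8%. South, on the same charges, comes to 16.9%, about half of it, with a mean [starting material] of 0.0254 M over the feed, and 41% of the starting material still free at 6.00 d. The neighbour flask is north-west with 0.074 M of coupling partner, which makes the partner the limiting reagent. Oak's share gives it 28.8% side product, and it holds 26.7% at 6.00 d.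

The earlier runs and the new flask are calculated for an exercise, noise included.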